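**Strategy.** The central ring (C1 acetoxy carbon, C2 and C5 aryl carbons, C3 and C6 carbonyl carbons, C4 hydroxyl carbon) is the quinone form of a hexasubstituted benzene with four oxygens and two para aryl groups. That benzene is made in one operation by a Danheiser benzannulation: a squarate-derived 2-benzyloxy-3-aryl-4-silyloxycyclobutenone supplies C4, C5, C6 and C1, an aryl siloxyalkyne supplies C2 and C3, and the C1–C2 and C3–C4 bonds form together. The ketene oxygen emerges as the only free hydroxyl group, on C1, where the acetyl group belongs. Acetylation, desilylation, hydrogenolysis and air oxidation finish the synthesis.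

Key step: step 6

Remark on the chemistry: the fully deprotected leuco ring (a benzene-1,2,4,5-tetrol with para aryl groups) has four equivalent oxygens, so any single acetyl group on a ring oxygen leads to the same quinone 22. Acetyl or silyl shifts between neighbouring ring oxygens late in the route are therefore harmless. Compounds 6 and 10 are taken as commercial.

**Step 1**
Reactants: 1 squaric acid; 2 benzyl alcohol
Product: 3 dibenzyl squarate [3,4-bis(benzyloxy)cyclobut-3-ene-1,2-dione]
Conditions: 2 (2.5 equiv in all), toluene, reflux, Dean–Stark trap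
Reagents that add atoms: benzyl alcohol (second equivalent), OCc1ccccc1
Why: Acid-autocatalysed azeotropic (Fischer-type) esterification of both hydroxyl groups of the vinylogous diacid, the usual way to dialkyl squarates, takes up two molecules of benzyl alcohol and is driven by removal of two molecules of water.

**Step 2**
Reactants: 3 dibenzyl squarate
Product: 4 2,3-bis(benzyloxy)-4-hydroxycyclobut-2-en-1-one (racemic)
Conditions: LiAlH(OtBu)3, THF, −78 → −20 °C; then H2O
Reagents that add atoms: none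
Why: The bulky hydride should add once, 1,2, to one of the two equivalent squarate carbonyls (chemoselective carbonyl reduction), giving the racemic 4-hydroxycyclobutenone.

**Step 3**
Reactants: 4 2,3-bis(benzyloxy)-4-hydroxycyclobut-2-en-1-one
Product: 5 2,3-bis(benzyloxy)-4-[(tert-butyldimethylsilyl)oxy]cyclobut-2-en-1-one (racemic)
Conditions: TBSCl, imidazole, DMF, 0 °C
Reagents that add atoms: tert-butyldimethylsilyl chloride, CC(C)(C)[Si](C)(C)Cl
Why: Silyl ether formation under non-acidic conditions caps the secondary alcohol and avoids the acid-triggered loss of the hydroxyl group of 4.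

**Step 4**
Reactants: 5 2,3-bis(benzyloxy)-4-[(tert-butyldimethylsilyl)oxy]cyclobut-2-en-1-one; 6 1-(benzyloxy)-4-bromobenzene
Product: 9 2-(benzyloxy)-3-[4-(benzyloxy)phenyl]-4-[(tert-butyldimethylsilyl)oxy]cyclobut-2-en-1-one (racemic), via aryllithium 7 (not isolated), via carbinol 8 (not isolated)
Conditions: 6, n-BuLi, THF, −78 °C; then 5, −78 °C; then 1 M HCl, 0 °C
Reagents that add atoms: water, O
Why: Lithium–bromine exchange and 1,2-addition of 7 to the only carbonyl of 5 give carbinol 8, which mild acid ionises so that water enters at the distal benzyloxy-bearing carbon and benzyl alcohol leaves (squarate-type 1,3-carbonyl transposition), placing the aryl group β to the new carbonyl while the silyloxy-bearing stereocentre stays racemic.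

**Step 5**
Reactants: 10 1-(benzyloxy)-4-ethynylbenzene
Product: 13 {[4-(benzyloxy)phenyl]ethynyl}oxy(triisopropyl)silane, via lithium acetylide 11 (not isolated), via lithium ynolate 12 (not isolated)
Conditions: LiN(SiMe3)2, THF, −78 °C; t-BuOOLi (from t-BuOOH and LiN(SiMe3)2), −78 → 0 °C; then i-Pr3SiOTf, −78 → 0 °C
Reagents that add atoms: tert-butyl hydroperoxide, CC(C)(C)OO; triisopropylsilyl trifluoromethanesulfonate, CC(C)[Si](C(C)C)(C(C)C)OS(=O)(=O)C(F)(F)F
Why: Oxidation of the lithium acetylide 11 by lithium tert-butyl peroxide gives ynolate 12, which the hard silyl triflate traps on oxygen (acetylide oxidation followed by O-silylation).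

**Step 6**
Reactants: 9 2-(benzyloxy)-3-[4-(benzyloxy)phenyl]-4-[(tert-butyldimethylsilyl)oxy]cyclobut-2-en-1-one; 13 {[4-(benzyloxy)phenyl]ethynyl}oxy(triisopropyl)silane
Product: 18 4-(benzyloxy)-2,5-bis[4-(benzyloxy)phenyl]-6-[(tert-butyldimethylsilyl)oxy]-3-[(triisopropylsilyl)oxy]phenol, via vinylketene 14 (not isolated), via vinylcyclobutenone 15 (not isolated), via dienylketene 16 (not isolated), via cyclohexadienone 17 (not isolated)
Conditions: toluene, 80 °C, then 110 °C, argon
Reagents that add atoms: none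
Why: Heating should open 9 by a conrotatory 4π electrocyclic reaction (silyloxy group outward) to vinylketene 14, whose ketene C=C adds to siloxyalkyne 13 in a [2+2] cycloaddition to give vinylcyclobutenone 15; 15 opens again (benzyloxy outward, vinyl inward) to dienylketene 16, which closes to cyclohexadienone 17 and tautomerises to 18. The closest known reaction is the Danheiser benzannulation of cyclobutenones with siloxyalkynes. The [2+2] step makes the two new carbon–carbon bonds (aryl-bearing alkyne carbon to the ketene carbonyl carbon, siloxy-bearing alkyne carbon to the benzyloxy-bearing carbon), and the six-membered ring is then closed by a thermal disrotatory 6π electrocyclisation of 16 that rejoins the former C1 and C4 of 9. No stereocentre remains, since the single stereocentres of 9, 15 and 17 are destroyed by ring opening and aromatisation. The step needs one orientation of the alkyne, the one that places the two aryl groups para, and the polarity of the partners secures it: the aryl-bearing carbon of the ynol ether is its nucleophilic end and the ketene carbonyl carbon is the electrophilic end. The ketene oxygen is left as the only free hydroxyl group of the new ring.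

**Step 7**
Reactants: 18 4-(benzyloxy)-2,5-bis[4-(benzyloxy)phenyl]-6-[(tert-butyldimethylsilyl)oxy]-3-[(triisopropylsilyl)oxy]phenol
Product: 19 4-(benzyloxy)-2,5-bis[4-(benzyloxy)phenyl]-6-[(tert-butyldimethylsilyl)oxy]-3-[(triisopropylsilyl)oxy]phenyl acetate
Conditions: Ac2O, pyridine, DMAP (cat.), CH2Cl2, rt
Reagents that add atoms: acetic anhydride, CC(=O)OC(C)=O
Why: DMAP-catalysed O-acylation (nucleophilic catalysis) of the only free hydroxyl group should fix the acetyl group on the oxygen created in the benzannulation.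

**Step 8**
Reactants: 19 4-(benzyloxy)-2,5-bis[4-(benzyloxy)phenyl]-6-[(tert-butyldimethylsilyl)oxy]-3-[(triisopropylsilyl)oxy]phenyl acetate
Product: 20 4-(benzyloxy)-2,5-bis[4-(benzyloxy)phenyl]-3,6-dihydroxyphenyl acetate
Conditions: HF·pyridine, pyridine, THF, 0 °C → rt, argon
Reagents that add atoms: none
Why: Fluoride-driven cleavage of the two aryl silyl ethers (desilylation through silicon–fluorine bond formation) under acidic, non-hydrolytic conditions should spare the aryl acetate and the benzyl ethers and free the para pair of hydroxyl groups.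

**Step 9**
Reactants: 20 4-(benzyloxy)-2,5-bis[4-(benzyloxy)phenyl]-3,6-dihydroxyphenyl acetate
Product: 22 4-hydroxy-2,5-bis(4-hydroxyphenyl)-3,6-dioxocyclohexa-1,4-dien-1-yl acetate (target), via leuco triol acetate 21 (not isolated)
Conditions: H2 (1 atm), Pd/C (10% Pd on carbon), EtOAc, rt; filter under argon; then air (O2), rt
Reagents that add atoms: none
Why: Palladium-catalysed hydrogenolysis should cleave the three benzyl ethers to leuco triol acetate 21, whose hydroxyhydroquinone core autoxidises in air to the more stable 2-hydroxy-1,4-quinone tautomer 22.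

**Compound list**
1 | squaric acid (3,4-dihydroxycyclobut-3-ene-1,2-dione) | O=C1C(=O)C(O)=C1O | starting material
2 | benzyl alcohol | OCc1ccccc1 | starting material
3 | dibenzyl squarate, 3,4-bis(benzyloxy)cyclobut-3-ene-1,2-dione | O=C1C(=O)C(OCc2ccccc2)=C1OCc1ccccc1 | intermediate
4 | 2,3-bis(benzyloxy)-4-hydroxycyclobut-2-en-1-one (racemic) | O=C1C(O)C(OCc2ccccc2)=C1OCc1ccccc1 | intermediate
5 | 2,3-bis(benzyloxy)-4-[(tert-butyldimethylsilyl)oxy]cyclobut-2-en-1-one (racemic) | O=C1C(O[Si](C)(C)C(C)(C)C)C(OCc2ccccc2)=C1OCc1ccccc1 | intermediate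
6 | 1-(benzyloxy)-4-bromobenzene | Brc1ccc(OCc2ccccc2)cc1 | starting material
7 | [4-(benzyloxy)phenyl]lithium | [Li]c1ccc(OCc2ccccc2)cc1 | intermediate (not isolated)
8 | 2,3-bis(benzyloxy)-1-[4-(benzyloxy)phenyl]-4-[(tert-butyldimethylsilyl)oxy]cyclobut-2-en-1-ol (racemic, mixture of diastereomers) | OC1(c2ccc(OCc3ccccc3)cc2)C(OCc2ccccc2)=C(OCc2ccccc2)C1O[Si](C)(C)C(C)(C)C | intermediate (not isolated)
9 | 2-(benzyloxy)-3-[4-(benzyloxy)phenyl]-4-[(tert-butyldimethylsilyl)oxy]cyclobut-2-en-1-one (racemic) | O=C1C(OCc2ccccc2)=C(c2ccc(OCc3ccccc3)cc2)C1O[Si](C)(C)C(C)(C)C | intermediate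
10 | 1-(benzyloxy)-4-ethynylbenzene | C#Cc1ccc(OCc2ccccc2)cc1 | starting material
11 | lithium [4-(benzyloxy)phenyl]acetylide | [Li]C#Cc1ccc(OCc2ccccc2)cc1 | intermediate (not isolated)
12 | lithium 2-[4-(benzyloxy)phenyl]ethynolate | [Li]OC#Cc1ccc(OCc2ccccc2)cc1 | intermediate (not isolated)
13 | {[4-(benzyloxy)phenyl]ethynyl}oxy(triisopropyl)silane | CC(C)[Si](OC#Cc1ccc(OCc2ccccc2)cc1)(C(C)C)C(C)C | intermediate
14 | (3E)-2-(benzyloxy)-3-[4-(benzyloxy)phenyl]-4-[(tert-butyldimethylsilyl)oxy]buta-1,3-dien-1-one (vinylketene) | O=C=C(OCc1ccccc1)/C(c1ccc(OCc2ccccc2)cc1)=C/O[Si](C)(C)C(C)(C)C | intermediate (not isolated)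
15 | 4-(benzyloxy)-2-[4-(benzyloxy)phenyl]-4-{(E)-1-[4-(benzyloxy)phenyl]-2-[(tert-butyldimethylsilyl)oxy]ethenyl}-3-[(triisopropylsilyl)oxy]cyclobut-2-en-1-one (racemic) | O=C1C(c2ccc(OCc3ccccc3)cc2)=C(O[Si](C(C)C)(C(C)C)C(C)C)C1(OCc1ccccc1)/C(c1ccc(OCc2ccccc2)cc1)=C/O[Si](C)(C)C(C)(C)C | intermediate (not isolated)
16 | (3Z,5E)-4-(benzyloxy)-2,5-bis[4-(benzyloxy)phenyl]-6-[(tert-butyldimethylsilyl)oxy]-3-[(triisopropylsilyl)oxy]hexa-1,3,5-trien-1-one (dienylketene) | O=C=C(c1ccc(OCc2ccccc2)cc1)/C(O[Si](C(C)C)(C(C)C)C(C)C)=C(OCc1ccccc1)\C(c1ccc(OCc2ccccc2)cc1)=C\O[Si](C)(C)C(C)(C)C | intermediate (not isolated)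
17 | 4-(benzyloxy)-2,5-bis[4-(benzyloxy)phenyl]-6-[(tert-butyldimethylsilyl)oxy]-3-[(triisopropylsilyl)oxy]cyclohexa-2,4-dien-1-one (racemic) | O=C1C(c2ccc(OCc3ccccc3)cc2)=C(O[Si](C(C)C)(C(C)C)C(C)C)C(OCc2ccccc2)=C(c2ccc(OCc3ccccc3)cc2)C1O[Si](C)(C)C(C)(C)C | intermediate (not isolated)
18 | 4-(benzyloxy)-2,5-bis[4-(benzyloxy)phenyl]-6-[(tert-butyldimethylsilyl)oxy]-3-[(triisopropylsilyl)oxy]phenol | Oc1c(-c2ccc(OCc3ccccc3)cc2)c(O[Si](C(C)C)(C(C)C)C(C)C)c(OCc2ccccc2)c(-c2ccc(OCc3ccccc3)cc2)c1O[Si](C)(C)C(C)(C)C | intermediate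
19 | 4-(benzyloxy)-2,5-bis[4-(benzyloxy)phenyl]-6-[(tert-butyldimethylsilyl)oxy]-3-[(triisopropylsilyl)oxy]phenyl acetate | CC(=O)Oc1c(-c2ccc(OCc3ccccc3)cc2)c(O[Si](C(C)C)(C(C)C)C(C)C)c(OCc2ccccc2)c(-c2ccc(OCc3ccccc3)cc2)c1O[Si](C)(C)C(C)(C)C | intermediate
20 | 4-(benzyloxy)-2,5-bis[4-(benzyloxy)phenyl]-3,6-dihydroxyphenyl acetate | CC(=O)Oc1c(-c2ccc(OCc3ccccc3)cc2)c(O)c(OCc2ccccc2)c(-c2ccc(OCc3ccccc3)cc2)c1O | intermediate
21 | 3,4,6-trihydroxy-2,5-bis(4-hydroxyphenyl)phenyl acetate (leuco triol acetate) | CC(=O)Oc1c(-c2ccc(O)cc2)c(O)c(O)c(-c2ccc(O)cc2)c1O | intermediate (not isolated)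
22 | 4-hydroxy-2,5-bis(4-hydroxyphenyl)-3,6-dioxocyclohexa-1,4-dien-1-yl acetate | CC(=O)OC1=C(c2ccc(O)cc2)C(=O)C(O)=C(c2ccc(O)cc2)C1=O | target

**Step count and risks**
Total steps: 9. Longest linear sequence: 8 (steps 1–4 and 6–9; step 5 is the one-step side branch).

Steps most likely to fail:

1. Step 6. The [2+2] capture of the hindered, fully substituted vinylketene by the internal siloxyalkyne may be outpaced by ketene dimerisation or by silyl transfer, or the second ring opening may turn the vinyl group outward so that ring closure stalls. Fallback (sets out from 6, comes back at 21): the six-membered ring is taken ready-made and arylated instead. Compound 6 is converted (n-BuLi, THF, −78 °C; B(Oi-Pr)3; aq. HCl) into [4-(benzyloxy)phenyl]boronic acid F1. Commercial tetrabromo-1,4-benzoquinone with NaOMe in MeOH should give 2,5-dibromo-3,6-dimethoxy-1,4-benzoquinone F2. A double Suzuki coupling of F2 with two equivalents of F1 (Pd(PPh3)4, Na2CO3, dioxane/H2O, 90 °C) should give 2,5-bis[4-(benzyloxy)phenyl]-3,6-dimethoxy-1,4-benzoquinone F3. Hydrolysis of the two vinylogous esters (NaOH, aq. dioxane; then HCl) should give 2,5-bis[4-(benzyloxy)phenyl]-3,6-dihydroxy-1,4-benzoquinone F4. One equivalent of Ac2O with pyridine at 0 °C should acetylate one of the two equivalent enolic hydroxyl groups to 2-acetoxy-3,6-bis[4-(benzyloxy)phenyl]-5-hydroxy-1,4-benzoquinone F5, to be separated from diacetate and unchanged F4. Hydrogenolysis of F5 under the conditions of step 9 gives 21, which air oxidises to 22.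

2. Step 4. After the aryllithium addition, migration of the silyl group to the neighbouring tertiary alkoxide, or ionisation with loss of the silyloxy group, may compete with the intended transposition. Fallback (sets out from 3 and 7, comes back at 9): the order of events is reversed so that the silyl group is put on last. Aryllithium 7 (from 6 as in step 4) is added to dibenzyl squarate 3 at −78 °C to give, as its lithium alkoxide, 2,3-bis(benzyloxy)-4-[4-(benzyloxy)phenyl]-4-hydroxycyclobut-2-en-1-one F6. In the same flask i-Bu2AlH reduces the remaining carbonyl to 2,3-bis(benzyloxy)-4-[4-(benzyloxy)phenyl]cyclobut-2-ene-1,4-diol F7. Dilute acid on work-up ionises the tertiary benzylic hydroxyl group and should give 2-(benzyloxy)-3-[4-(benzyloxy)phenyl]-4-hydroxycyclobut-2-en-1-one F8. Silylation (TBSCl, imidazole, DMF, 0 °C) gives 9.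

3. Step 8. Cleavage of the hindered triisopropylsilyl ether may be slow, and during prolonged exposure the acetyl group may be lost by solvolysis once the neighbouring oxygen is free. Fallback (sets out from 19, comes back at 21): the silyl ethers are removed oxidatively instead of by fluoride. Treatment of 19 with (NH4)2Ce(NO3)6 in MeCN/H2O at 0 °C should oxidise the para pair of silyloxy carbons directly to 2-acetoxy-5-(benzyloxy)-3,6-bis[4-(benzyloxy)phenyl]-1,4-benzoquinone F9. Under the conditions of step 9 this is reduced and debenzylated to 21, which air oxidises to 22.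

**Further compounds**
F1 | step 6 | [4-(benzyloxy)phenyl]boronic acid | OB(O)c1ccc(OCc2ccccc2)cc1
F2 | step 6 | 2,5-dibromo-3,6-dimethoxy-1,4-benzoquinone | COC1=C(Br)C(=O)C(OC)=C(Br)C1=O
F3 | step 6 | 2,5-bis[4-(benzyloxy)phenyl]-3,6-dimethoxy-1,4-benzoquinone | COC1=C(c2ccc(OCc3ccccc3)cc2)C(=O)C(OC)=C(c2ccc(OCc3ccccc3)cc2)C1=O
F4 | step 6 | 2,5-bis[4-(benzyloxy)phenyl]-3,6-dihydroxy-1,4-benzoquinone | OC1=C(c2ccc(OCc3ccccc3)cc2)C(=O)C(O)=C(c2ccc(OCc3ccccc3)cc2)C1=O
F5 | step 6 | 2-acetoxy-3,6-bis[4-(benzyloxy)phenyl]-5-hydroxy-1,4-benzoquinone | CC(=O)OC1=C(c2ccc(OCc3ccccc3)cc2)C(=O)C(O)=C(c2ccc(OCc3ccccc3)cc2)C1=O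
F6 | step 4 | 2,3-bis(benzyloxy)-4-[4-(benzyloxy)phenyl]-4-hydroxycyclobut-2-en-1-one (racemic) | O=C1C(OCc2ccccc2)=C(OCc2ccccc2)C1(O)c1ccc(OCc2ccccc2)cc1
F7 | step 4 | 2,3-bis(benzyloxy)-4-[4-(benzyloxy)phenyl]cyclobut-2-ene-1,4-diol (racemic, mixture of diastereomers) | OC1C(OCc2ccccc2)=C(OCc2ccccc2)C1(O)c1ccc(OCc2ccccc2)cc1
F8 | step 4 | 2-(benzyloxy)-3-[4-(benzyloxy)phenyl]-4-hydroxycyclobut-2-en-1-one (racemic) | O=C1C(OCc2ccccc2)=C(c2ccc(OCc3ccccc3)cc2)C1O
F9 | step 8 | 2-acetoxy-5-(benzyloxy)-3,6-bis[4-(benzyloxy)phenyl]-1,4-benzoquinone | CC(=O)OC1=C(c2ccc(OCc3ccccc3)cc2)C(=O)C(OCc2ccccc2)=C(c2ccc(OCc3ccccc3)cc2)C1=O
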